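**Plan** (ring A = cyclohexane of the left half, ring B = its seven-membered lactone, ring C = cyclohexene of the right half; PMB = 4-methoxybenzyl, TBS = tert-butyldimethylsilyl)

- Cut 1: the ester C–O bond between the CH2O arm on the carbinol carbon of ring A and the acryloyl carbonyl, giving a right-half acid and a left-half diol.
- Cut 2: in the right half the trisubstituted C=C (olefination, back to a ring C carbaldehyde); in the left half the C=C of ring B (metathesis), its lactone C–O bond, the tertiary C–O bond (directed epoxidation) and the ring–CO2H bond ([2,3] shift).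
- Cut 3: both carbocycles converge on one cyclohexene. Ring C is a cyclohexene whose alkene carbon bears CH2OH and whose two neighbouring sp3 carbons carry the side chain and the isopropyl group cis. That is the retron of an endo [4+2] addition of an (E)-1,3-disubstituted butadiene to an acrylic acid derivative, and ring A holds the same iPr–CH–CH(side chain)–CH–C(CH2O) sequence.
- Forward: diene + acrylimide give the cyclohexene (step 4); acyl becomes isopropyl (5–8); right-half acid (9–13); from the same cyclohexene ring A is functionalised and ring B closed (14–25); esterification (26); deprotection (27).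
- Stereochemistry: the (S)-benzyloxazolidinone fixes the isopropyl-bearing carbon of both halves and, through endo addition, its cis neighbour in ring C. In ring A the CH2OH carbon enters anti to the CH2OTBS arm, the epoxide oxygen syn to that CH2OH, and the formyl-bearing carbon is then inverted by equilibration into a cis-fused lactol. The acrylate geometry comes from an (E)-selective olefination (right) and from ring constraint (left).

Key step: step 4

Remark: boronate 5, phosphonoacrylate 18, stannane 24 and bromoacrylate 39 are taken as purchasable reagents.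

**Step 1**
Reactants: 1 4-methoxybenzyl alcohol; 2 2,3-dibromopropene
Product: 4 2-bromoallyl PMB ether, via sodium 4-methoxybenzyl oxide 3 (not isolated)
Conditions: NaH, THF/DMF, 0 °C; then 2, 0 °C → rt
Reagents that add atoms: none
Why: Williamson ether synthesis; the alkoxide displaces the allylic bromide by SN2 while the vinylic C–Br bond is inert.

**Step 2**
Reactants: 4 2-bromoallyl PMB ether; 5 (E)-3-(TBS-oxy)prop-1-enylboronic acid pinacol ester
Product: 6 (E)-1-(TBS-oxy)-4-(PMB-oxymethyl)penta-2,4-diene
Conditions: Pd(PPh3)4 (5 mol %), K3PO4, THF/H2O, 60 °C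
Reagents that add atoms: none
Why: Suzuki–Miyaura coupling; oxidative addition of zerovalent palladium into the vinylic C–Br bond, transmetalation and reductive elimination all retain geometry, so the (E)-alkene of 5 is carried into the diene.

**Step 3**
Reactants: 7 (S)-4-benzyloxazolidin-2-one; 8 acryloyl chloride
Product: 10 (S)-3-acryloyl-4-benzyloxazolidin-2-one, via lithium oxazolidinide 9 (not isolated)
Conditions: n-BuLi, THF, −78 °C; then 8, −78 → 0 °C
Reagents that add atoms: none
Why: N-acylation of the lithiated carbamate by the acid chloride, the standard preparation of N-acyl oxazolidinones; the stereocentre of 7 is not involved.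

**Step 4**
Reactants: 6 diene; 10 acrylimide
Product: 11 (S)-4-benzyl-3-{(1R,2S)-2-[(TBS-oxy)methyl]-4-[(PMB-oxy)methyl]cyclohex-3-ene-1-carbonyl}oxazolidin-2-one
Conditions: Et2AlCl (1.4 equiv), CH2Cl2, −78 °C
Reagents that add atoms: none
Why: Et2AlCl binds both imide carbonyls of 10, locking the acryloyl unit s-cis and lowering its LUMO, and the diene adds in a concerted suprafacial [4+2] cycloaddition; the closest known reaction is the auxiliary-controlled Diels–Alder addition of N-acryloyl oxazolidinones to acyclic dienes. The six-membered ring closes by intermolecular cycloaddition, one new C–C bond joining the acyl-bearing carbon to the CH2OTBS-bearing diene terminus and the other joining the acrylate CH2 to the diene CH2 terminus. The step needs regiocontrol, and the substrate reinforces it: the terminal substituent and the internal CH2OPMB substituent both place the largest HOMO coefficient on the unsubstituted CH2 terminus, which bonds to the acrylate β-carbon, so the ring alkene lies between the CH2OPMB-bearing carbon and the allylic stereocentre. The CH2OTBS-bearing stereocentre is set cis to the acyl group by endo approach of the (E)-diene. The acyl-bearing stereocentre is set by the benzyl group of the auxiliary, which covers the Re face of the acrylate α-carbon in the chelate so that the diene adds to the Si face, giving (1R,2S). The ether oxygens are weaker donors than the chelating imide, so the PMB and silyl ethers should survive at −78 °C.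

**Step 5**
Reactants: 11 cycloadduct
Product: 12 (1R,2S)-N-methoxy-N-methyl-2-[(TBS-oxy)methyl]-4-[(PMB-oxy)methyl]cyclohex-3-ene-1-carboxamide
Conditions: MeNHOMe·HCl, AlMe3, CH2Cl2, 0 °C → rt
Reagents that add atoms: N,O-dimethylhydroxylamine hydrochloride, CNOC.Cl
Why: aluminium amide transamination of the N-acyl oxazolidinone; attack at the exocyclic carbonyl releases the auxiliary without touching the α-stereocentre.

**Step 6**
Reactants: 12 Weinreb amide
Product: 13 1-{(1R,2S)-2-[(TBS-oxy)methyl]-4-[(PMB-oxy)methyl]cyclohex-3-en-1-yl}ethan-1-one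
Conditions: MeMgBr, THF, 0 °C; aq. NH4Cl
Reagents that add atoms: methylmagnesium bromide, C[Mg]Br
Why: Weinreb ketone synthesis; the chelated adduct persists until work-up, so addition stops at the methyl ketone and the cis α-centre is not exposed to base as a ketone.

**Step 7**
Reactants: 13 methyl ketone
Product: 14 cis-isopropenyl cyclohexene, tert-butyl({(1S,6R)-3-[(PMB-oxy)methyl]-6-(prop-1-en-2-yl)cyclohex-2-en-1-yl}methoxy)dimethylsilane
Conditions: Ph3PCH3Br, KOtBu, THF, 0 °C → rt
Reagents that add atoms: methyltriphenylphosphonium bromide, C[P+](c1ccccc1)(c1ccccc1)c1ccccc1.[Br-]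
Why: Wittig methylenation; the ylide should add to the methyl ketone faster than it removes the hindered ring methine proton, so the cis arrangement is kept.

**Step 8**
Reactants: 14 isopropenyl compound
Product: 15 tert-butyl({(1R,6S)-6-isopropyl-3-[(PMB-oxy)methyl]cyclohex-2-en-1-yl}methoxy)dimethylsilane (common intermediate; CH2OTBS and isopropyl cis)
Conditions: H2 (1 atm), RhCl(PPh3)3 (5 mol %), benzene, rt
Reagents that add atoms: none
Why: homogeneous hydrogenation with RhCl(PPh3)3 reduces the 1,1-disubstituted alkene in preference to the trisubstituted ring alkene and does not cleave allylic or benzylic ethers.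

**Step 9**
Reactants: 15 common intermediate
Product: 16 {(1R,6S)-6-isopropyl-3-[(PMB-oxy)methyl]cyclohex-2-en-1-yl}methanol
Conditions: Bu4NF, THF, 0 °C → rt
Reagents that add atoms: none
Why: fluoride desilylation; the PMB ether and the alkene are inert.

**Step 10**
Reactants: 16 alcohol
Product: 17 (1R,6S)-6-isopropyl-3-[(PMB-oxy)methyl]cyclohex-2-ene-1-carbaldehyde
Conditions: Dess–Martin periodinane, NaHCO3, CH2Cl2, 0 °C; used crude
Reagents that add atoms: none
Why: Dess–Martin oxidation under buffered, non-basic conditions should give the β,γ-unsaturated aldehyde without epimerisation at the allylic α-carbon or migration of the ring alkene.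

**Step 11**
Reactants: 1 4-methoxybenzyl alcohol; 18 ethyl 2-(diethoxyphosphoryl)acrylate
Product: 19 ethyl 2-(diethoxyphosphoryl)-3-(PMB-oxy)propanoate (racemic)
Conditions: KOtBu (10 mol %), THF, 0 °C → rt
Reagents that add atoms: none
Why: oxa-Michael addition to the doubly activated alkene; the stabilised phosphonate carbanion is protonated by more alcohol, so the base is catalytic.

**Step 12**
Reactants: 19 phosphonate; 17 aldehyde
Product: 21 ethyl (E)-3-{(1R,6S)-6-isopropyl-3-[(PMB-oxy)methyl]cyclohex-2-en-1-yl}-2-[(PMB-oxy)methyl]prop-2-enoate, via sodium phosphonate 20 (not isolated)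
Conditions: NaH (1.0 equiv), 19 (1.1 equiv), THF, 0 °C; then 17, −78 → 0 °C
Reagents that add atoms: none
Why: Horner–Wadsworth–Emmons olefination; reversible addition of the α-substituted phosphonoacetate anion and syn-elimination should place the ester trans to the ring, and the weakly basic anion, used without excess, should leave the aldehyde α-centre intact.

**Step 13**
Reactants: 21 ethyl ester
Product: 22 (E)-3-{(1R,6S)-6-isopropyl-3-[(PMB-oxy)methyl]cyclohex-2-en-1-yl}-2-[(PMB-oxy)methyl]prop-2-enoic acid (right-half acid)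
Conditions: LiOH, THF/MeOH/H2O, rt; aq. HCl to pH 3
Reagents that add atoms: lithium hydroxide, [Li+].[OH-]
Why: saponification of the ethyl ester; ethers and both alkenes are stable to aqueous hydroxide at room temperature.

**Step 14**
Reactants: 15 common intermediate
Product: 23 {(3R,4S)-3-[(TBS-oxy)methyl]-4-isopropylcyclohex-1-en-1-yl}methanol
Conditions: DDQ, CH2Cl2/pH 7 buffer, 0 °C
Reagents that add atoms: none
Why: oxidative PMB ether cleavage (benzylic hydride abstraction by DDQ, then hydrolysis); the silyl ether survives.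

**Step 15**
Reactants: 23 allylic alcohol; 24 tributyl(iodomethyl)stannane
Product: 26 tributyl[({(3R,4S)-3-[(TBS-oxy)methyl]-4-isopropylcyclohex-1-en-1-yl}methoxy)methyl]stannane, via potassium alkoxide 25 (not isolated)
Conditions: KH, THF, 0 °C; then 24, 18-crown-6 (cat.), 0 °C → rt
Reagents that add atoms: none
Why: Williamson etherification; SN2 displacement of the primary iodide by the allylic alkoxide.

**Step 16**
Reactants: 26 stannylmethyl ether
Product: 28 {(1S,2R,3S)-2-[(TBS-oxy)methyl]-3-isopropyl-6-methylidenecyclohexyl}methanol, via alkoxymethyllithium 27 (not isolated)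
Conditions: n-BuLi, THF, −78 °C; aq. NH4Cl
Reagents that add atoms: none
Why: Wittig–Still [2,3]-sigmatropic rearrangement after tin–lithium exchange; the CH2O unit is delivered to the ring alkene carbon on the face anti to the neighbouring CH2OTBS group (pseudoaxial because isopropyl keeps the equatorial site), and the alkene moves to the exocyclic position.

**Step 17**
Reactants: 28 homoallylic alcohol
Product: 29 {(3R,4R,5R,6S)-5-[(TBS-oxy)methyl]-6-isopropyl-1-oxaspiro[2.5]octan-4-yl}methanol (epoxide oxygen cis to CH2OH)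
Conditions: VO(acac)2 (5 mol %), t-BuOOH, CH2Cl2, 0 °C → rt
Reagents that add atoms: tert-butyl hydroperoxide, CC(C)(C)OO
Why: hydroxyl-directed vanadium-catalysed epoxidation of a homoallylic alcohol; the vanadium-bound alkoxide delivers oxygen to the alkene face syn to CH2OH, which is also the face not covered by the CH2OTBS arm.

**Step 18**
Reactants: 29 epoxy alcohol; 1 4-methoxybenzyl alcohol
Product: 31 (1R,2R,3R,4S)-3-[(TBS-oxy)methyl]-2-(hydroxymethyl)-4-isopropyl-1-[(PMB-oxy)methyl]cyclohexan-1-ol, via potassium 4-methoxybenzyl oxide 30 (not isolated)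
Conditions: 1 (5 equiv), KH (3 equiv), THF/DMPU, 0 °C; then 29, 60 °C; aq. NH4Cl
Reagents that add atoms: none
Why: base-mediated epoxide opening; the potassium alkoxide, a stronger nucleophile than its sodium counterpart in THF/DMPU, attacks the CH2 carbon by SN2, so the tertiary C–O bond and its configuration are kept, and the opening is done before any carbonyl is placed β to the epoxide, which avoids eliminative opening.

**Step 19**
Reactants: 31 diol
Product: 32 (1S,2R,5S,6R)-6-[(TBS-oxy)methyl]-2-hydroxy-5-isopropyl-2-[(PMB-oxy)methyl]cyclohexane-1-carboxylic acid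
Conditions: TEMPO (20 mol %), PhI(OAc)2, MeCN/H2O, rt
Reagents that add atoms: water, O
Why: TEMPO/PhI(OAc)2 oxidation of the primary alcohol through the aldehyde hydrate to the acid; the tertiary alcohol and both ethers are inert.

**Step 20**
Reactants: 32 silyl ether acid
Product: 33 (1S,2R,5S,6R)-2-hydroxy-6-(hydroxymethyl)-5-isopropyl-2-[(PMB-oxy)methyl]cyclohexane-1-carboxylic acid
Conditions: HF·pyridine, pyridine/THF, 0 °C → rt
Reagents that add atoms: none
Why: fluoride desilylation under mildly acidic conditions; the PMB ether is stable and the trans hydroxy acid cannot lactonise easily.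

**Step 21**
Reactants: 33 hydroxy acid
Product: 36 cis-fused 3,7-dihydroxy-4-isopropyl-7-[(PMB-oxy)methyl]hexahydro-2-benzofuran-1(3H)-one (pseudo-acid; lactol carbon as a mixture), via trans aldehyde acid 34 (not isolated), via cis aldehyde acid 35 (not isolated)
Conditions: Dess–Martin periodinane, NaHCO3, CH2Cl2, 0 °C; then DBU, THF, rt; aq. citric acid
Reagents that add atoms: none
Why: Dess–Martin oxidation gives the aldehyde, and DBU-mediated enolisation (α-epimerisation) equilibrates the formyl-bearing carbon; the cis isomer should be drained as the cis-fused hydroxy-γ-lactone (ring-chain tautomer of a γ-oxo acid), where the one-carbon arm is equatorial and free of the 1,3-diaxial clash with CH2OPMB, so this centre ends trans to isopropyl.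

**Step 22**
Reactants: 36 pseudo-acid
Product: 38 (1S,2R,5S,6S)-6-ethenyl-2-hydroxy-5-isopropyl-2-[(PMB-oxy)methyl]cyclohexane-1-carboxylic acid, via potassium cis formyl carboxylate 37 (not isolated)
Conditions: Ph3PCH3Br, KHMDS (4 equiv each), THF, −78 → 0 °C; aq. HCl to pH 3
Reagents that add atoms: methyltriphenylphosphonium bromide, C[P+](c1ccccc1)(c1ccccc1)c1ccccc1.[Br-]
Why: Wittig methylenation of a lactol; the first equivalent of ylide deprotonates the hydroxy lactone, which opens to the potassium carboxylate of the cis aldehyde, and this should be trapped by further ylide at low temperature faster than it re-equilibrates.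

**Step 23**
Reactants: 38 vinyl acid; 39 tert-butyl 2-(bromomethyl)acrylate
Product: 41 2-(tert-butoxycarbonyl)allyl ester of 38, via caesium carboxylate 40 (not isolated)
Conditions: Cs2CO3, DMF, 0 °C → rt
Reagents that add atoms: none
Why: carboxylate O-alkylation by the allylic bromide (SN2 and SN2′ give the same ester); the tertiary hydroxyl is not alkylated under carbonate conditions.

**Step 24**
Reactants: 41 diene ester
Product: 42 tert-butyl (5aR,6S,9R,9aS)-9-hydroxy-6-isopropyl-9-[(PMB-oxy)methyl]-1-oxo-1,3,5a,6,7,8,9,9a-octahydro-2-benzoxepine-4-carboxylate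
Conditions: second-generation Hoveyda–Grubbs catalyst (C31H38Cl2N2ORu, 10 mol %), toluene (2 mM), 80 °C
Reagents that add atoms: none
Why: ring-closing metathesis; the ruthenium alkylidene forms at the vinyl group and closes onto the 1,1-disubstituted acrylate, and because the new alkene is endocyclic in a seven-membered ring the ester must lie trans to ring A, a closure possible only because the vinyl and acyloxy arms are cis.

**Step 25**
Reactants: 42 PMB ether
Product: 43 tert-butyl (5aR,6S,9R,9aS)-9-hydroxy-9-(hydroxymethyl)-6-isopropyl-1-oxo-1,3,5a,6,7,8,9,9a-octahydro-2-benzoxepine-4-carboxylate (left-half diol)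
Conditions: DDQ, water-saturated CH2Cl2/pH 7 buffer, 0 °C → rt
Reagents that add atoms: none
Why: oxidative PMB ether cleavage; excess water should hydrolyse the benzylic cation before the hindered tertiary hydroxyl can capture it.

**Step 26**
Reactants: 22 right-half acid; 43 left-half diol
Product: 45 fully protected target (bis-PMB ether, tert-butyl ester), via mixed anhydride 44 (not isolated)
Conditions: 2,4,6-Cl3C6H2COCl, Et3N, toluene, rt; then 43, DMAP, rt
Reagents that add atoms: none
Why: Yamaguchi esterification; DMAP transfers the acyl group from the mixed anhydride to the primary hydroxyl, the tertiary hydroxyl being too hindered to compete.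

**Step 27**
Reactants: 45 protected target
Product: 46 CNP0361406.6
Conditions: TFA, anisole, CH2Cl2, 0 °C
Reagents that add atoms: none
Why: acidolysis; both PMB ethers and the tert-butyl ester ionise to stabilised cations that are trapped by anisole or lost as isobutene, while the lactone and the acrylate ester are stable to anhydrous acid at 0 °C.

**Compound list**

1 | 4-methoxybenzyl alcohol | COc1ccc(CO)cc1 | starting material
2 | 2,3-dibromopropene | C=C(Br)CBr | starting material
3 | sodium 4-methoxybenzyl oxide | COc1ccc(C[O-])cc1.[Na+] | intermediate (not isolated)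
4 | 2-bromoallyl PMB ether | C=C(Br)COCc1ccc(OC)cc1 | intermediate
5 | (E)-3-(TBS-oxy)prop-1-enylboronic acid pinacol ester | CC(C)(C)[Si](C)(C)OC/C=C/B1OC(C)(C)C(C)(C)O1 | starting material
6 | (E)-1-(TBS-oxy)-4-(PMB-oxymethyl)penta-2,4-diene | C=C(COCc1ccc(OC)cc1)/C=C/CO[Si](C)(C)C(C)(C)C | intermediate
7 | (S)-4-benzyloxazolidin-2-one | O=C1N[C@@H](Cc2ccccc2)CO1 | starting material
8 | acryloyl chloride | C=CC(=O)Cl | starting material
9 | lithium (S)-4-benzyl-2-oxooxazolidin-3-ide | [Li]N1[C@@H](Cc2ccccc2)COC1=O | intermediate (not isolated)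
10 | (S)-3-acryloyl-4-benzyloxazolidin-2-one | C=CC(=O)N1[C@@H](Cc2ccccc2)COC1=O | intermediate
11 | cis cycloadduct, (1R,2S) imide | CC(C)(C)[Si](C)(C)OC[C@H]1C=C(COCc2ccc(OC)cc2)CC[C@H]1C(=O)N3C(=O)OC[C@@H]3Cc4ccccc4 | intermediate
12 | (1R,2S) Weinreb amide | CC(C)(C)[Si](C)(C)OC[C@H]1C=C(COCc2ccc(OC)cc2)CC[C@H]1C(=O)N(C)OC | intermediate
13 | (1R,2S) methyl ketone | CC(C)(C)[Si](C)(C)OC[C@H]1C=C(COCc2ccc(OC)cc2)CC[C@H]1C(C)=O | intermediate
14 | cis isopropenyl cyclohexene | CC(C)(C)[Si](C)(C)OC[C@H]1C=C(COCc2ccc(OC)cc2)CC[C@H]1C(C)=C | intermediate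
15 | (1R,6S) cis isopropyl cyclohexene, common intermediate | CC(C)(C)[Si](C)(C)OC[C@H]1C=C(COCc2ccc(OC)cc2)CC[C@H]1C(C)C | intermediate
16 | ring C primary alcohol | OC[C@H]1C=C(COCc2ccc(OC)cc2)CC[C@H]1C(C)C | intermediate
17 | ring C cis carbaldehyde | O=C[C@H]1C=C(COCc2ccc(OC)cc2)CC[C@H]1C(C)C | intermediate
18 | ethyl 2-(diethoxyphosphoryl)acrylate | C=C(C(=O)OCC)P(=O)(OCC)OCC | starting material
19 | ethyl 2-(diethoxyphosphoryl)-3-(PMB-oxy)propanoate | CCOC(=O)C(COCc1ccc(OC)cc1)P(=O)(OCC)OCC | intermediate
20 | sodium salt of 19 | CCOC(=O)[C-](COCc1ccc(OC)cc1)P(=O)(OCC)OCC.[Na+] | intermediate (not isolated)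
21 | right-half (E)-ethyl ester | CCOC(=O)/C(=C/[C@H]1C=C(COCc2ccc(OC)cc2)CC[C@H]1C(C)C)COCc3ccc(OC)cc3 | intermediate
22 | right-half (E)-acid | OC(=O)/C(=C/[C@H]1C=C(COCc2ccc(OC)cc2)CC[C@H]1C(C)C)COCc3ccc(OC)cc3 | intermediate
23 | (3R,4S) allylic alcohol | CC(C)[C@@H]1CCC(CO)=C[C@@H]1CO[Si](C)(C)C(C)(C)C | intermediate
24 | tributyl(iodomethyl)stannane | CCCC[Sn](CI)(CCCC)CCCC | starting material
25 | potassium alkoxide of 23 | CC(C)[C@@H]1CCC(C[O-])=C[C@@H]1CO[Si](C)(C)C(C)(C)C.[K+] | intermediate (not isolated)
26 | stannylmethyl ether | CC(C)[C@@H]1CCC(COC[Sn](CCCC)(CCCC)CCCC)=C[C@@H]1CO[Si](C)(C)C(C)(C)C | intermediate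
27 | alkoxymethyllithium | CC(C)[C@@H]1CCC(COC[Li])=C[C@@H]1CO[Si](C)(C)C(C)(C)C | intermediate (not isolated)
28 | (1S,2R,3S) methylidene alcohol (CH2OH trans to CH2OTBS; CH2OTBS cis to isopropyl) | CC(C)[C@@H]1CCC(=C)[C@@H](CO)[C@@H]1CO[Si](C)(C)C(C)(C)C | intermediate
29 | spiro-epoxy alcohol (epoxide O cis to CH2OH) | CC(C)[C@@H]1CC[C@]2(CO2)[C@@H](CO)[C@@H]1CO[Si](C)(C)C(C)(C)C | intermediate
30 | potassium 4-methoxybenzyl oxide | COc1ccc(C[O-])cc1.[K+] | intermediate (not isolated)
31 | diol PMB ether (tertiary OH cis to CH2OH) | CC(C)[C@@H]1CC[C@](O)(COCc2ccc(OC)cc2)[C@@H](CO)[C@@H]1CO[Si](C)(C)C(C)(C)C | intermediate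
32 | β-hydroxy acid, TBS ether | CC(C)[C@@H]1CC[C@](O)(COCc2ccc(OC)cc2)[C@@H](C(=O)O)[C@@H]1CO[Si](C)(C)C(C)(C)C | intermediate
33 | dihydroxy acid (CH2OH trans to CO2H) | CC(C)[C@@H]1CC[C@](O)(COCc2ccc(OC)cc2)[C@@H](C(=O)O)[C@@H]1CO | intermediate
34 | trans aldehyde acid (formyl cis to isopropyl) | CC(C)[C@@H]1CC[C@](O)(COCc2ccc(OC)cc2)[C@@H](C(=O)O)[C@@H]1C=O | intermediate (not isolated)
35 | cis aldehyde acid (formyl trans to isopropyl, cis to CO2H) | CC(C)[C@@H]1CC[C@](O)(COCc2ccc(OC)cc2)[C@@H](C(=O)O)[C@H]1C=O | intermediate (not isolated)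
36 | cis-fused hydroxy-γ-lactone (pseudo-acid) | CC(C)[C@@H]1CC[C@](O)(COCc2ccc(OC)cc2)[C@H]2C(=O)OC(O)[C@@H]12 | intermediate
37 | potassium salt of the cis aldehyde acid (open form of 36) | CC(C)[C@@H]1CC[C@](O)(COCc2ccc(OC)cc2)[C@@H](C(=O)[O-])[C@H]1C=O.[K+] | intermediate (not isolated)
38 | (1S,2R,5S,6S) vinyl acid | CC(C)[C@@H]1CC[C@](O)(COCc2ccc(OC)cc2)[C@@H](C(=O)O)[C@H]1C=C | intermediate
39 | tert-butyl 2-(bromomethyl)acrylate | C=C(CBr)C(=O)OC(C)(C)C | starting material
40 | caesium carboxylate of 38 | CC(C)[C@@H]1CC[C@](O)(COCc2ccc(OC)cc2)[C@@H](C(=O)[O-])[C@H]1C=C.[Cs+] | intermediate (not isolated)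
41 | metathesis precursor, 2-(tert-butoxycarbonyl)allyl ester | CC(C)[C@@H]1CC[C@](O)(COCc2ccc(OC)cc2)[C@@H](C(=O)OCC(=C)C(=O)OC(C)(C)C)[C@H]1C=C | intermediate
42 | (5aR,6S,9R,9aS) bicyclic lactone PMB ether | CC(C)[C@@H]1CC[C@](O)(COCc2ccc(OC)cc2)[C@H]2C(=O)OCC(C(=O)OC(C)(C)C)=C[C@@H]12 | intermediate
43 | (5aR,6S,9R,9aS) bicyclic lactone diol, left half | CC(C)[C@@H]1CC[C@](O)(CO)[C@H]2C(=O)OCC(C(=O)OC(C)(C)C)=C[C@@H]12 | intermediate
44 | mixed 2,4,6-trichlorobenzoic anhydride of 22 | O=C(OC(=O)c1c(Cl)cc(Cl)cc1Cl)/C(=C/[C@H]2C=C(COCc3ccc(OC)cc3)CC[C@H]2C(C)C)COCc4ccc(OC)cc4 | intermediate (not isolated)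
45 | protected target (two PMB ethers, tert-butyl ester) | CC(C)[C@@H]1CC[C@](O)(COC(=O)/C(=C/[C@H]2C=C(COCc3ccc(OC)cc3)CC[C@H]2C(C)C)COCc4ccc(OC)cc4)[C@H]5C(=O)OCC(C(=O)OC(C)(C)C)=C[C@@H]15 | intermediate
46 | CNP0361406.6, (5aR,6S,9R,9aS)-9-hydroxy-9-{[(2E)-2-(hydroxymethyl)-3-[(1R,6S)-3-(hydroxymethyl)-6-isopropylcyclohex-2-en-1-yl]prop-2-enoyl]oxymethyl}-6-isopropyl-1-oxo-1,3,5a,6,7,8,9,9a-octahydro-2-benzoxepine-4-carboxylic acid | CC(C)[C@@H]1CC[C@](O)(COC(=O)/C(=C/[C@H]2C=C(CO)CC[C@H]2C(C)C)CO)[C@H]2C(=O)OCC(C(=O)O)=C[C@@H]12 | target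

**Count**

Total: 27 steps. Longest linear sequence: 21 steps (1, 2, 4–8, 14–27).

**Steps most likely to fail, with fallbacks**

Step 21. The base-mediated equilibration at the formyl-bearing ring carbon may stop at a mixture of epimers, or the β-hydroxy acid may be lost by retro-aldol cleavage. The fallback sets this centre by syn-hydrogenation instead of equilibration and sets out from hydroxy acid 33. After the same oxidation, the crude γ-oxo acid, whatever its configuration, is heated with Ac2O/NaOAc (80 °C) to the enol lactone F1, in which the carbon in question is sp2. Hydrogenation (H2, Rh/Al2O3, EtOAc) should add hydrogen on the face that already carries the ring-fusion hydrogen and give the cis-fused γ-lactone F2. LiOH (THF/H2O) opens it to the lithium hydroxy carboxylate F3, which is oxidised as the salt (TEMPO, PhI(OAc)2, CH2Cl2) and acidified, coming back to the route at pseudo-acid 36.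

Step 24. Ring closure onto the 1,1-disubstituted, electron-poor alkene may lose out to intermolecular metathesis at the vinyl group, and the alkylidene may decompose first. The fallback replaces metathesis by olefination and lactonisation and sets out from pseudo-acid 36. tert-Butyl diethylphosphonoacetate is condensed with paraformaldehyde (piperidine, then TsOH) to tert-butyl 2-(diethoxyphosphoryl)acrylate F4, and alcohol 1 is added as in step 11 to give the tert-butyl phosphonate F5. Its sodium salt (2.2 equiv, THF) olefinates 36 to the (E)-seco acid F6. DDQ removes both PMB ethers to give the triol acid F7. Mitsunobu lactonisation (PPh3, DIAD, THF, high dilution) should activate the unhindered allylic primary alcohol rather than the neopentyl-type one and close the seven-membered lactone, coming back to the route at diol 43.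

Step 27. In acid, PMB cations may alkylate the ring C alkene, the allylic alcohols may ionise, or the tertiary alcohol may dehydrate. The fallback unmasks in stages without protic acid and sets out from 45. DDQ (water-saturated CH2Cl2, pH 7 buffer) removes both PMB ethers to give the diol tert-butyl ester F8. TMSOTf/2,6-lutidine (CH2Cl2, 0 °C) exchanges the tert-butyl ester for a trimethylsilyl ester while silylating the hydroxyl groups, giving the persilylated compound F9. Aqueous citric acid in MeOH hydrolyses all Si–O bonds and comes back to the route at 46.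

**Further compounds**

F1 | step 21 | enol lactone (ring-fusion C=C to the lactone CH) | CC(C)[C@@H]1CC[C@](O)(COCc2ccc(OC)cc2)[C@H]2C(=O)OC=C12
F2 | step 21 | cis-fused γ-lactone | CC(C)[C@@H]1CC[C@](O)(COCc2ccc(OC)cc2)[C@H]2C(=O)OC[C@@H]12
F3 | step 21 | lithium cis hydroxy carboxylate | CC(C)[C@@H]1CC[C@](O)(COCc2ccc(OC)cc2)[C@@H](C(=O)[O-])[C@H]1CO.[Li+]
F4 | step 24 | tert-butyl 2-(diethoxyphosphoryl)acrylate | C=C(C(=O)OC(C)(C)C)P(=O)(OCC)OCC
F5 | step 24 | tert-butyl 2-(diethoxyphosphoryl)-3-(PMB-oxy)propanoate | CC(C)(C)OC(=O)C(COCc1ccc(OC)cc1)P(=O)(OCC)OCC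
F6 | step 24 | (E)-seco acid, bis-PMB ether | CC(C)[C@@H]1CC[C@](O)(COCc2ccc(OC)cc2)[C@@H](C(=O)O)[C@H]1/C=C(/C(=O)OC(C)(C)C)COCc3ccc(OC)cc3
F7 | step 24 | (E)-triol acid | CC(C)[C@@H]1CC[C@](O)(CO)[C@@H](C(=O)O)[C@H]1/C=C(/C(=O)OC(C)(C)C)CO
F8 | step 27 | tert-butyl ester of the target | CC(C)[C@@H]1CC[C@](O)(COC(=O)/C(=C/[C@H]2C=C(CO)CC[C@H]2C(C)C)CO)[C@H]3C(=O)OCC(C(=O)OC(C)(C)C)=C[C@@H]13
F9 | step 27 | tris(trimethylsilyl) ether trimethylsilyl ester of the target | CC(C)[C@@H]1CC[C@](O[Si](C)(C)C)(COC(=O)/C(=C/[C@H]2C=C(CO[Si](C)(C)C)CC[C@H]2C(C)C)CO[Si](C)(C)C)[C@H]3C(=O)OCC(C(=O)O[Si](C)(C)C)=C[C@@H]13
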